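(All runs stem from a simulated flask from invented constants; noise was put on by code.)

The amounts in the red run level off, and since it is the flask asked about, I have to choose what to do with it at 6.0 d.

| flask | starting material | reagent | second substrate | remark | time |
|---|---|---|---|---|---|
| red | 1 M | 0.90 M | 1 M | the very flask that is asked about, followed so far |  |
| flask | 1.0 M | 0.900 M | 1.00 M |  | 6.0 d |

- red (time / h: target / %, starting material / %): 10.0: 37.0, 35.7; 30.0: 48.2, 25.9; 60.0: 52.0, 22.4; 96.0: 49.6, 19.8

(scatter of a reading: 1 percentage point)

- south-west: at 6.0 d take out 90 % of the target then present, then wait 12 d
- south: at 6.0 d add starting material, 50.0 % of the amount charged, then wait 12 d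
- east: change nothing and wait 12 d more

* target, in percent of the starting material first charged, at 6.0 d
* the option that brings most further target ("none" if no option brings more than 2 percentage points) (south-west / south / east / none)
* target present, with what was taken out counted in, in percent of the starting material first charged, after south
* target present, with what was taken out counted in, in percent of the starting material first charged, after east

- target that was removed still counts
- additions bring no volume worth counting

Between the last two readings of the red run, target falls 2.4 percentage points and starting material 2.6 points. So I read them as lost together, one for one. Target decays there with a time constant of 762 h, at a mean starting material of 21.1 %. This is the target lifetime: the time constant of the late loss of target, which I take as inversely proportional to free starting material.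

Carried forward to 6.0 d:

target = 49.6 % × exp(−48.0 h / lifetime) = 46.6 %

starting material = 16.8 %, falling by the same points

The loss is slow, but what about the stall? I form the reaction quotient, target / (starting material × reagent not in target), in fractions of the charge. It reads 4.45, then 6.11, then 6.20. The last two are about equal, so I treat the stall as an equilibrium that refills after a disturbance. With 43.4 % of reagent not in target, I solve the quotient for each refill, then hold starting material at its new level through the wait, which is rough:

south-west: refill 9.8 points, lifetime 2310 h, target 54.7 %

south: refill 20 points, lifetime 346 h, target 29.0 %

east: lifetime 958 h, target 34.5 %

South-west gives more than the others, a gain of 8.1 points, so I would take the target out.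

The forecast differs on the choice: it gives 48 %, none, 46.5 % after south and 44 % after east, holding that “Removing target doesn't help because the stall isn't equilibrium”.

The flask gives 46.3 %, and south-west brings 8.3 points, against −16 points for south, which ends at 29.9 %, and −15 points for east, which ends at 31.0 %.

    starting material + reagent ⇌ target (K = 9.70 L mol⁻¹, k = 0.100 L mol⁻¹ h⁻¹)
    second substrate + reagent ⇌ second product (K = 0.0690 L mol⁻¹, k = 0.00990 L mol⁻¹ h⁻¹)
    starting material + target → side product (k = 0.00850 L mol⁻¹ h⁻¹)
    starting material ⇌ dormant form (K = 0.640, k = 0.100 h⁻¹)
    target → over-reaction product (k = 1.00 × 10⁻⁴ h⁻¹)

In the flask left alone, target falls from 46.3 % to 31.0 % over 12 d, an average time constant of 719 h, shorter than the target lifetime of 957 h I reckoned for east. In the neighbour charged with 1.5 M of reagent, starting material is 9.0 %, against 16.6 % in the flask at 144 h, so my rule stretches the target lifetime there by a factor of 1.84, and that neighbour holds 64.0 % of target.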